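**Retrosynthetic overview**

1. The target is a 6-aryl (2S)-flavanone (rings A, B, C; O1, C2, C3, C4, C4a, C5–C8, C8a) joined through C6 to ring B' of a flavone (rings A', B', C'). The last disconnections are the four benzyl ethers (hydrogenolysis) and the C4 ketone, which is carried as a spiro-1,3-dithiane.
2. The biaryl bond from C6 of ring A to the ring B' carbon ortho to its methoxy group is made by Suzuki coupling of a 6-iodoflavan dithioketal with the flavone boronate. Ring C' of the flavone is made in its own branch (chalcone, then iodine/DMSO).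
3. Ring C of the flavanone is made by a (3+3) union of (R)-2-(4-methoxyphenyl)oxirane with a 2-(6-fluoroaryl)-2-lithio-1,3-dithiane. Strain-releasing epoxide opening makes C3–C4, and the alkoxide set free then displaces fluoride to make O1–C8a.
4. Enabling feature: O1–C2–C3 of ring C is the open form of an aryl oxirane, and C4 and C8a are 1,3-related through C4a of ring A. C4 is a carbonyl carbon (an acyl anion as its dithiane) and C8a is an oxygen-bearing arene carbon para to C6 that can carry fluoride, so the fluorine position fixes the 6-linkage and the epoxide delivers C2.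
5. Order of ring formation: ring C (step 7) and ring C' (step 10) in separate branches; all benzene rings are bought.

Key step: step 7

Assumption: the biaryl axis between ring A and ring B' carries three small ortho substituents and is taken as freely rotating, in line with the single stereodescriptor of the structure, so only C2 is controlled.

**Route**

Step 1
Reactants: 1 5-fluorobenzene-1,3-diol
Product: 2 5-fluoro-2-iodobenzene-1,3-diol
Conditions: I2 (1.05 equiv), NaHCO3, H2O/THF, 0 °C → rt
Reagents that add atoms: iodine, II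
Why: Electrophilic aromatic iodination of a resorcinol under aqueous hydrogen carbonate conditions should go to the carbon between the two hydroxyl groups, which here is also para to fluorine.

Step 2
Reactants: 2 5-fluoro-2-iodobenzene-1,3-diol
Product: 3 1,3-bis(benzyloxy)-5-fluoro-2-iodobenzene
Conditions: BnBr (2.2 equiv), K2CO3, DMF, 50 °C
Reagents that add atoms: benzyl bromide, BrCc1ccccc1
Why: Williamson ether synthesis on both phenols gives benzyl ethers that should tolerate the later amide base, alkoxide and palladium steps and leave by hydrogenolysis while the two methyl ethers stay.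

Step 3
Reactants: 3 1,3-bis(benzyloxy)-5-fluoro-2-iodobenzene
Product: 4 2,4-bis(benzyloxy)-6-fluoro-3-iodobenzaldehyde
Conditions: POCl3, DMF, 0 → 75 °C; then H2O
Reagents that add atoms: N,N-dimethylformamide, CN(C)C=O; water, O
Why: Vilsmeier–Haack formylation can only occur at the two free positions, which are equivalent by symmetry and each ortho and para to a benzyloxy group, so a single aldehyde with CHO ortho to fluorine should form.

Step 4
Reactants: 4 2,4-bis(benzyloxy)-6-fluoro-3-iodobenzaldehyde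
Product: 5 2-[2,4-bis(benzyloxy)-6-fluoro-3-iodophenyl]-1,3-dithiane
Conditions: propane-1,3-dithiol, I2 (10 mol %), CHCl3, rt
Reagents that add atoms: propane-1,3-dithiol, SCCCS
Why: Thioacetalization (Corey–Seebach dithiane formation) turns the future C4 carbonyl carbon into an acyl anion equivalent, and mild iodine catalysis avoids Lewis acid/thiol cleavage of the benzyl ethers.

Step 5
Reactants: 6 2-chloro-1-(4-methoxyphenyl)ethan-1-one
Product: 7 (1R)-2-chloro-1-(4-methoxyphenyl)ethan-1-ol
Conditions: (R)-2-methyl-CBS-oxazaborolidine (10 mol %), BH3·SMe2, THF, 0 °C; then H2O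
Reagents that add atoms: none
Why: Corey–Bakshi–Shibata reduction with the (R)-oxazaborolidine should deliver hydride to the ketone face that gives the (R)-chlorohydrin (aryl as the large group), which sets the only stereocentre of the target.

Step 6
Reactants: 7 (1R)-2-chloro-1-(4-methoxyphenyl)ethan-1-ol
Product: 8 (2R)-2-(4-methoxyphenyl)oxirane
Conditions: NaH, THF, 0 °C → rt (used crude, no acid contact)
Reagents that add atoms: none
Why: Intramolecular Williamson reaction (3-exo-tet) closes the epoxide without touching the stereocentre, and anhydrous base avoids solvolysis of the acid-labile p-methoxyphenyl oxirane.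

Step 7
Reactants: 5 2-[2,4-bis(benzyloxy)-6-fluoro-3-iodophenyl]-1,3-dithiane; 8 (2R)-2-(4-methoxyphenyl)oxirane
Product: 12 (2S)-5,7-bis(benzyloxy)-6-iodo-2-(4-methoxyphenyl)spiro[chromane-4,2'-[1,3]dithiane], via lithiated dithiane 9 (not isolated), via lithium alkoxide 10 (not isolated), via potassium alkoxide 11 (not isolated)
Conditions: LiN(i-Pr)2 (1.1 equiv), THF, −78 → −30 °C; 8 (1.3 equiv), DMPU, −30 → 0 °C; then KOt-Bu (1.2 equiv), 60 °C, dark
Reagents that add atoms: none
Why: Amide-base deprotonation gives the 2-lithio-1,3-dithiane 9 (Corey–Seebach acyl anion equivalent), which opens oxirane 8 by SN2 attack at the unsubstituted CH2 carbon and so forms the C3–C4 bond with release of ring strain, and after cation exchange the potassium alkoxide 11 lets O1 displace fluoride from C8a by addition–elimination (intramolecular SNAr), forming the O1–C8a bond. The closest known reaction types are dithiane-anion openings of styrene oxides used for flavanones and alkoxide cyclizations of 3-(2-fluoroaryl)propanols to chromans, telescoped here into a formal (3+3) annulation. Ring C is closed in a 6-exo-trig addition–elimination mode at the fluorine-bearing carbon, helped by the gem-disubstituted dithiane carbon (Thorpe–Ingold effect) and the two inductively withdrawing meta benzyloxy groups. No stereocentre is created, because C2 comes from epoxide 8 with all four of its bonds intact, so (R)-8 maps onto (2S)-12 only through a change in CIP priorities. The step needs attack at CH2 and not at the benzylic carbon, which the bulky tertiary carbanion and the absence of strong Lewis acids should secure, and O-arylation that gives the 6-linked and not the 8-linked flavanone, which is secured because fluorine is the only competent leaving group on ring A and sits ortho to the dithiane carbon and para to the iodine-bearing carbon. Because C4 is a dithioketal, the alkoxide cannot undergo retro-aldol cleavage or elimination and C2 cannot epimerize by ring opening.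

Step 8
Reactants: 13 1-(2,4,6-trihydroxyphenyl)ethan-1-one
Product: 14 1-[2,4-bis(benzyloxy)-6-hydroxyphenyl]ethan-1-one
Conditions: BnBr (2.1 equiv), K2CO3, DMF, rt
Reagents that add atoms: benzyl bromide, BrCc1ccccc1
Why: Williamson ether synthesis should leave free the hydroxyl that is hydrogen-bonded to the acetyl group, since it is the least nucleophilic of the three.

Step 9
Reactants: 14 1-[2,4-bis(benzyloxy)-6-hydroxyphenyl]ethan-1-one; 15 3-bromo-4-methoxybenzaldehyde
Product: 16 (2E)-1-[2,4-bis(benzyloxy)-6-hydroxyphenyl]-3-(3-bromo-4-methoxyphenyl)prop-2-en-1-one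
Conditions: KOH, EtOH/THF, rt → 40 °C
Reagents that add atoms: none
Why: Claisen–Schmidt condensation (crossed aldol addition followed by E1cB dehydration) should give the (E)-2'-hydroxychalcone.

Step 10
Reactants: 16 (2E)-1-[2,4-bis(benzyloxy)-6-hydroxyphenyl]-3-(3-bromo-4-methoxyphenyl)prop-2-en-1-one
Product: 17 5,7-bis(benzyloxy)-2-(3-bromo-4-methoxyphenyl)-4H-chromen-4-one
Conditions: I2 (10 mol %), DMSO, 130 °C
Reagents that add atoms: none
Why: Iodine/DMSO oxidative cyclization of a 2'-hydroxychalcone (6-endo oxa-Michael closure, then iodination and elimination at C3 with DMSO as terminal oxidant) closes ring C' of the flavone.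

Step 11
Reactants: 17 5,7-bis(benzyloxy)-2-(3-bromo-4-methoxyphenyl)-4H-chromen-4-one
Product: 18 5,7-bis(benzyloxy)-2-[4-methoxy-3-(4,4,5,5-tetramethyl-1,3,2-dioxaborolan-2-yl)phenyl]-4H-chromen-4-one
Conditions: B2pin2, PdCl2(dppf) (5 mol %), KOAc, 1,4-dioxane, 90 °C
Reagents that add atoms: bis(pinacolato)diboron, CC1(C)OB(OC1(C)C)B1OC(C)(C)C(C)(C)O1
Why: Miyaura borylation of the aryl bromide uses only a weak acetate base, which the flavone carbonyl and the benzyl ethers should tolerate.

Step 12
Reactants: 12 (2S)-5,7-bis(benzyloxy)-6-iodo-2-(4-methoxyphenyl)spiro[chromane-4,2'-[1,3]dithiane]; 18 5,7-bis(benzyloxy)-2-[4-methoxy-3-(4,4,5,5-tetramethyl-1,3,2-dioxaborolan-2-yl)phenyl]-4H-chromen-4-one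
Product: 19 5,7-bis(benzyloxy)-2-{3-[(2S)-5,7-bis(benzyloxy)-2-(4-methoxyphenyl)spiro[chromane-4,2'-[1,3]dithian]-6-yl]-4-methoxyphenyl}-4H-chromen-4-one
Conditions: Pd(OAc)2 (5 mol %), SPhos (10 mol %), K3PO4, toluene/H2O, 90 °C
Reagents that add atoms: none
Why: Suzuki–Miyaura coupling with a dialkylbiarylphosphine ligand is a standard answer to tri-ortho-substituted biaryls, and with C4 masked as a dithioketal the base can neither open ring C nor epimerize C2.

Step 13
Reactants: 19 5,7-bis(benzyloxy)-2-{3-[(2S)-5,7-bis(benzyloxy)-2-(4-methoxyphenyl)spiro[chromane-4,2'-[1,3]dithian]-6-yl]-4-methoxyphenyl}-4H-chromen-4-one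
Product: 20 5,7-bis(benzyloxy)-2-{3-[(2S)-5,7-bis(benzyloxy)-2-(4-methoxyphenyl)-4-oxochroman-6-yl]-4-methoxyphenyl}-4H-chromen-4-one
Conditions: MeI (excess), CaCO3, MeCN/H2O, 45 °C
Reagents that add atoms: water, O
Why: Alkylative dithiane hydrolysis (S-methylation, then hydrolysis of a thionium ion stabilized by electron-rich ring A) runs near neutrality under CaCO3 buffering, so the flavanone should be set free without ring opening at C2.

Step 14
Reactants: 20 5,7-bis(benzyloxy)-2-{3-[(2S)-5,7-bis(benzyloxy)-2-(4-methoxyphenyl)-4-oxochroman-6-yl]-4-methoxyphenyl}-4H-chromen-4-one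
Product: 21 5,7-dihydroxy-2-{3-[(2S)-5,7-dihydroxy-2-(4-methoxyphenyl)-4-oxochroman-6-yl]-4-methoxyphenyl}-4H-chromen-4-one (CNP0081547.1)
Conditions: H2 (1 atm), Pd/C (10 wt %), EtOAc/MeOH, rt
Reagents that add atoms: none
Why: Catalytic hydrogenolysis of the four benzyl ethers is neutral, so C2 should keep its configuration, and the aryl methyl ethers and the flavone C2=C3 bond should survive at room temperature and ambient pressure.

**Compound list**

1 | 5-fluorobenzene-1,3-diol | Oc1cc(O)cc(F)c1 | starting material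
2 | 5-fluoro-2-iodobenzene-1,3-diol | Oc1cc(F)cc(O)c1I | intermediate
3 | 1,3-bis(benzyloxy)-5-fluoro-2-iodobenzene | Fc1cc(OCc2ccccc2)c(I)c(OCc2ccccc2)c1 | intermediate
4 | 2,4-bis(benzyloxy)-6-fluoro-3-iodobenzaldehyde | O=Cc1c(F)cc(OCc2ccccc2)c(I)c1OCc1ccccc1 | intermediate
5 | 2-[2,4-bis(benzyloxy)-6-fluoro-3-iodophenyl]-1,3-dithiane | Fc1cc(OCc2ccccc2)c(I)c(OCc2ccccc2)c1C1SCCCS1 | intermediate
6 | 2-chloro-1-(4-methoxyphenyl)ethan-1-one | COc1ccc(C(=O)CCl)cc1 | starting material
7 | (1R)-2-chloro-1-(4-methoxyphenyl)ethan-1-ol | COc1ccc([C@@H](O)CCl)cc1 | intermediate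
8 | (2R)-2-(4-methoxyphenyl)oxirane | COc1ccc([C@@H]2CO2)cc1 | intermediate
9 | {2-[2,4-bis(benzyloxy)-6-fluoro-3-iodophenyl]-1,3-dithian-2-yl}lithium | [Li]C1(c2c(F)cc(OCc3ccccc3)c(I)c2OCc2ccccc2)SCCCS1 | intermediate
10 | lithium (1S)-2-{2-[2,4-bis(benzyloxy)-6-fluoro-3-iodophenyl]-1,3-dithian-2-yl}-1-(4-methoxyphenyl)ethan-1-olate | COc1ccc([C@@H](O[Li])CC2(c3c(F)cc(OCc4ccccc4)c(I)c3OCc3ccccc3)SCCCS2)cc1 | intermediate
11 | potassium (1S)-2-{2-[2,4-bis(benzyloxy)-6-fluoro-3-iodophenyl]-1,3-dithian-2-yl}-1-(4-methoxyphenyl)ethan-1-olate | COc1ccc([C@@H](O[K])CC2(c3c(F)cc(OCc4ccccc4)c(I)c3OCc3ccccc3)SCCCS2)cc1 | intermediate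
12 | (2S)-5,7-bis(benzyloxy)-6-iodo-2-(4-methoxyphenyl)spiro[chromane-4,2'-[1,3]dithiane] | COc1ccc([C@@H]2CC3(SCCCS3)c3c(OCc4ccccc4)c(I)c(OCc4ccccc4)cc3O2)cc1 | intermediate
13 | 1-(2,4,6-trihydroxyphenyl)ethan-1-one | CC(=O)c1c(O)cc(O)cc1O | starting material
14 | 1-[2,4-bis(benzyloxy)-6-hydroxyphenyl]ethan-1-one | CC(=O)c1c(O)cc(OCc2ccccc2)cc1OCc1ccccc1 | intermediate
15 | 3-bromo-4-methoxybenzaldehyde | COc1ccc(C=O)cc1Br | starting material
16 | (2E)-1-[2,4-bis(benzyloxy)-6-hydroxyphenyl]-3-(3-bromo-4-methoxyphenyl)prop-2-en-1-one | COc1ccc(/C=C/C(=O)c2c(O)cc(OCc3ccccc3)cc2OCc2ccccc2)cc1Br | intermediate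
17 | 5,7-bis(benzyloxy)-2-(3-bromo-4-methoxyphenyl)-4H-chromen-4-one | COc1ccc(-c2cc(=O)c3c(OCc4ccccc4)cc(OCc4ccccc4)cc3o2)cc1Br | intermediate
18 | 5,7-bis(benzyloxy)-2-[4-methoxy-3-(4,4,5,5-tetramethyl-1,3,2-dioxaborolan-2-yl)phenyl]-4H-chromen-4-one | COc1ccc(-c2cc(=O)c3c(OCc4ccccc4)cc(OCc4ccccc4)cc3o2)cc1B1OC(C)(C)C(C)(C)O1 | intermediate
19 | 5,7-bis(benzyloxy)-2-{3-[(2S)-5,7-bis(benzyloxy)-2-(4-methoxyphenyl)spiro[chromane-4,2'-[1,3]dithian]-6-yl]-4-methoxyphenyl}-4H-chromen-4-one | COc1ccc([C@@H]2CC3(SCCCS3)c3c(OCc4ccccc4)c(-c4cc(-c5cc(=O)c6c(OCc7ccccc7)cc(OCc7ccccc7)cc6o5)ccc4OC)c(OCc4ccccc4)cc3O2)cc1 | intermediate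
20 | 5,7-bis(benzyloxy)-2-{3-[(2S)-5,7-bis(benzyloxy)-2-(4-methoxyphenyl)-4-oxochroman-6-yl]-4-methoxyphenyl}-4H-chromen-4-one | COc1ccc([C@@H]2CC(=O)c3c(OCc4ccccc4)c(-c4cc(-c5cc(=O)c6c(OCc7ccccc7)cc(OCc7ccccc7)cc6o5)ccc4OC)c(OCc4ccccc4)cc3O2)cc1 | intermediate
21 | 5,7-dihydroxy-2-{3-[(2S)-5,7-dihydroxy-2-(4-methoxyphenyl)-4-oxochroman-6-yl]-4-methoxyphenyl}-4H-chromen-4-one | COc1ccc([C@@H]2CC(=O)c3c(cc(O)c(-c4cc(-c5cc(=O)c6c(O)cc(O)cc6o5)ccc4OC)c3O)O2)cc1 | target

**Step count**

Total steps: 14. Longest linear sequence: 8 steps (1, 2, 3, 4, 7, 12, 13, 14).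

**Steps most likely to fail**

Step 7. The non-activated fluoride may resist displacement by the alkoxide, the hot alkoxide base may reduce the aryl iodide, or lithium-ion-promoted isomerization or benzylic opening of the electron-rich oxirane may compete with attack at CH2. The fallback moves the ring closure to the ketone oxidation level, where the carbonyl activates the fluoride. It sets out from 5 and 8: the sequence is stopped after the epoxide opening and quenched with NH4Cl to give (1S)-2-{2-[2,4-bis(benzyloxy)-6-fluoro-3-iodophenyl]-1,3-dithian-2-yl}-1-(4-methoxyphenyl)ethan-1-ol F1. Alkylative dithiane hydrolysis (MeI, CaCO3, MeCN/H2O) should give (3S)-1-[2,4-bis(benzyloxy)-6-fluoro-3-iodophenyl]-3-hydroxy-3-(4-methoxyphenyl)propan-1-one F2. Carbonyl-activated intramolecular SNAr (Cs2CO3, MeCN, 0 °C → rt, short contact time) should give (2S)-5,7-bis(benzyloxy)-6-iodo-2-(4-methoxyphenyl)chroman-4-one F3. Suzuki coupling of F3 with 18 under weakly basic conditions (Pd(OAc)2, SPhos, K3PO4, toluene/H2O, 60 °C) comes back to the route at 20.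

Step 12. Oxidative addition and transmetalation at the doubly ortho-substituted iodide may be slow, so that protodeboronation of 18 or catalyst deactivation by the thioketal sulfur takes over. The fallback changes the organometallic partner. It sets out from 12: iodine–magnesium exchange (i-PrMgCl·LiCl, THF, 0 °C → rt) should give [(2S)-5,7-bis(benzyloxy)-2-(4-methoxyphenyl)spiro[chromane-4,2'-[1,3]dithian]-6-yl]magnesium chloride F4. Transmetalation with ZnCl2 should give [(2S)-5,7-bis(benzyloxy)-2-(4-methoxyphenyl)spiro[chromane-4,2'-[1,3]dithian]-6-yl]zinc chloride F5. Negishi coupling of F5 with bromoflavone 17 (Pd(OAc)2, SPhos, THF, 60 °C) comes back to the route at 19.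

Step 1. Iodination may go to a carbon between fluorine and a hydroxyl group, or run on to di-iodides. The fallback replaces electrophilic substitution by directed ortho-metalation. It sets out from 1: MOMCl, i-Pr2NEt, CH2Cl2 should give 1-fluoro-3,5-bis(methoxymethoxy)benzene F6. n-BuLi (THF, −78 → −40 °C) should lithiate the carbon flanked by the two chelating MOM ethers to give [4-fluoro-2,6-bis(methoxymethoxy)phenyl]lithium F7. Quenching with I2 should give 5-fluoro-2-iodo-1,3-bis(methoxymethoxy)benzene F8. HCl in MeOH removes both MOM groups and comes back to the route at 2.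

**Further compounds**

F1 | step 7 | (1S)-2-{2-[2,4-bis(benzyloxy)-6-fluoro-3-iodophenyl]-1,3-dithian-2-yl}-1-(4-methoxyphenyl)ethan-1-ol | COc1ccc([C@@H](O)CC2(c3c(F)cc(OCc4ccccc4)c(I)c3OCc3ccccc3)SCCCS2)cc1
F2 | step 7 | (3S)-1-[2,4-bis(benzyloxy)-6-fluoro-3-iodophenyl]-3-hydroxy-3-(4-methoxyphenyl)propan-1-one | COc1ccc([C@@H](O)CC(=O)c2c(F)cc(OCc3ccccc3)c(I)c2OCc2ccccc2)cc1
F3 | step 7 | (2S)-5,7-bis(benzyloxy)-6-iodo-2-(4-methoxyphenyl)chroman-4-one | COc1ccc([C@@H]2CC(=O)c3c(OCc4ccccc4)c(I)c(OCc4ccccc4)cc3O2)cc1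
F4 | step 12 | [(2S)-5,7-bis(benzyloxy)-2-(4-methoxyphenyl)spiro[chromane-4,2'-[1,3]dithian]-6-yl]magnesium chloride | COc1ccc([C@@H]2CC3(SCCCS3)c3c(OCc4ccccc4)c([Mg]Cl)c(OCc4ccccc4)cc3O2)cc1
F5 | step 12 | [(2S)-5,7-bis(benzyloxy)-2-(4-methoxyphenyl)spiro[chromane-4,2'-[1,3]dithian]-6-yl]zinc chloride | COc1ccc([C@@H]2CC3(SCCCS3)c3c(OCc4ccccc4)c([Zn]Cl)c(OCc4ccccc4)cc3O2)cc1
F6 | step 1 | 1-fluoro-3,5-bis(methoxymethoxy)benzene | COCOc1cc(F)cc(OCOC)c1
F7 | step 1 | [4-fluoro-2,6-bis(methoxymethoxy)phenyl]lithium | [Li]c1c(OCOC)cc(F)cc1OCOC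
F8 | step 1 | 5-fluoro-2-iodo-1,3-bis(methoxymethoxy)benzene | COCOc1cc(F)cc(OCOC)c1I
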